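**Structural features**

The target is a phenylcoumaran neolignan ester. Ring A is the benzo ring of a 2,3-dihydrobenzofuran, with a methoxy group at C7 and a three-carbon chain at C5. Ring B (4-hydroxy-3-methoxyphenyl) sits on C2, a hydroxymethyl group sits on C3, and the C5 chain ends in an (E)-4-hydroxy-3-methoxycinnamate (ring C). C2 (R) and C3 (S) are adjacent, trans, and the only stereocentres. C2 is both benzylic to ring B and bound to O1, so with a free para-phenol it can ionise under acid or open through a para-quinone methide under base; either event erases C2. The cinnamate excludes hydrogenolysis, hydride and strong base once it is in place, and the two primary alcohols must be told apart, since only the chain one is acylated. The real difficulty is therefore absolute control at C2/C3 on an electron-rich, easily ionised heterocycle, not the carbon count, because rings A, B and C are all guaiacyl units available from cheap phenols. The key step uses the fact that, once O1–C2 exists as an aryl benzyl ether, the C2–H bonds lie five atoms from C3 (C3–C3a–C7a–O1–C2) and are activated by both O1 and ring B, so a carbene at C3 can insert there and close the ring.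

**Logic of the disconnections**

22 ⇒ 21. The Si–O bonds at the ring B phenol and at the C3 hydroxymethyl group are cut last. The phenol must stay masked while bases are in use and the C3 alcohol must stay masked while the chain alcohol is acylated. The gain is that every earlier step handles a non-phenolic benzylic ether. The demand is a buffered fluoride step that spares the cinnamate and the O1–C2 bond.

21 ⇒ 19 + 20. The O–CH2 bond of the chain ester is cut, because it is the only link between ring C and the core. This splits the target into the stereodefined core and an achiral commodity acid. The forward step must esterify 20 without masking its phenol, and 19 may carry only one free hydroxyl.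

19 ⇒ 18 ⇒ 17 ⇒ 16. No skeletal bond is cut. The chain silyl ether is restored (18), the C3 silyl ether is removed (17), and the CH2OH is raised to the ester (16). The ester is what makes C3 a carbene acceptor and what lets C3 be equilibrated. The two primary alcohols are distinguished simply by when they appear. The demands are a hydride reduction that spares silyl ethers and an acid solvolysis that discriminates an alkyl TBS ether from a TBDPS ether and an aryl TIPS ether.

16 ⇒ 15 ⇒ 14. C3 is first inverted (16 from 15), then the C2–C3 bond is cut to a carbene at C3 and a C–H bond at C2. This removes the ring and both stereocentres in one move and leaves an achiral aryl benzyl ether. The forward step must distinguish two enantiotopic benzylic hydrogens and must insert only at the 1,5 position.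

14 ⇒ 13 ⇒ 12 ⇒ 11 ⇒ 10. The C=N2 bond is cut (diazo transfer retron), then the acetate side chain is traced back through acid and aldehyde to an allyl group. An allyl group is robust, and its position can be fixed by a sigmatropic shift. The demand is an alkene cleavage that tolerates two electron-rich rings and two silyl ethers.

10 ⇒ 6 + 9. The bond between the ring A oxygen and the ring B benzylic carbon (the future O1–C2) is cut while C2 is still a CH2 group. The molecule falls into two guaiacyl pieces of similar size. The forward step must alkylate a doubly ortho-substituted phenol without losing the aryl silyl ether.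

6 ⇒ 5 ⇒ 4 ⇒ 3 ⇒ 1. The ring A–allyl C–C bond is cut along a Claisen retron to an O-allyl ether, the chain silyl ether is removed, the O-allyl bond is cut, and the chain alcohol is traced to a terminal alkene. Everything then derives from one bulk phenol with the ring A oxygenation already correct. The demands are chemoselective phenol allylation and a single free ortho position, both of which the structure provides.

9 ⇒ 8 ⇒ 7. The benzylic alcohol is traced to the aldehyde and the aryl Si–O bond is cut. Ring B then comes from a commodity aldehyde in two routine steps.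

**Other disconnections considered**

Alternative 1: The cut is C2–C3 and O1–C2 together, so that C2 with ring B arrives as a one-carbon unit and ring A with C3 as a four-atom unit.
- Forward key step: base would expel sulfinate from the sulfone A2 to give the ortho-quinone methide A4 (exocyclic carbon = C3) and deprotonate the chiral sulfonium salt A3. The ylide carbon would add to C3 of A4, and the phenoxide would then displace the sulfide at C2, a formal [4+1] annulation giving A1.
- In its favour: it is convergent and makes two bonds and the ring in one flask. C3 arrives at the alcohol oxidation level, so no ester reduction is needed. Trans is the expected result of anti betaine closure.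
- Against it here: the stereochemical information sits in a stoichiometric sulfide and must control a bimolecular addition between two short-lived planar partners. A4 has hydrogens next to the methide carbon, so a 1,5-hydrogen shift to an ortho-hydroxystyrene can compete with capture. A3 is a strong benzylating agent that may simply O-alkylate the phenoxide of A2.
- Structure: both plans give the same trans ring. A1 already has its two primary oxygens differentiated (silyl ether versus latent alkene), so hydroboration–oxidation, esterification with 20 and one desilylation would finish the synthesis in 3 steps against 5 here; on this point the alternative is better.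
- Mechanism: the chosen plan sets C2 by a catalyst in an intramolecular step of a well-known type and corrects C3 thermodynamically, whereas the alternative must set both centres at once. On diastereocontrol the two are equal; on the security of enantiocontrol the chosen plan is stronger.
- Step economy: roughly equal overall, since A2 and A3 each need several steps from 1 and 7.

Alternative 2: The cut is C3a–C7a and C6–C7, that is ring A itself. Four ring A carbons and the C7 oxygen come from a 2,4-disubstituted furan, and C7 and C7a come from an ethynyl ether on the C2 oxygen.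
- Forward key step: (Ph3P)AuNTf2 would activate the alkyne of A6, the furan would attack it, and reorganisation of the furan ring into a phenol would deliver ring A and the dihydrofuran together in A5.
- In its favour: it is an isomerisation with full atom economy. C2 and C3 are made beforehand and take no part, so the key step cannot erode them; on this point it is better than the chosen plan. The phenol appears exactly at C7, and its O-methylation would give 18, so from 18 on the two plans are equal.
- Against it here: A6 needs both stereocentres built in an open chain by separate asymmetric chemistry, the less accessible 2,4-substitution pattern of the furan, and a terminal ynol ether on a secondary, doubly activated benzylic oxygen. Such ethers tend to rearrange to ketenes or ionise, and their preparation uses strong base that endangers the aryl silyl ether.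
- Structure: ring A is built from scratch, although 1 supplies it intact in the chosen plan.
- Mechanism: it is stereochemically innocent, but chemoselectivity with a labile ynol ether is less secure than insertion into an activated C–H bond.
- Step economy: clearly worse before the key step; marginally better after it (1 step to 18 against 2).

Alternative 3: The cut is O1–C2 only.
- Forward key step: catalytic p-toluenesulfonic acid would ionise the carbinol A8 (either epimer) to the ring B para-quinone methide A9. The ring A phenol would add to the methide carbon (5-exo-trig) anti to the C3 substituent, giving trans A7.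
- In its favour: it is stereoconvergent at C2, so only C3 must be made enantioselectively. It uses no metal and no diazo compound, which makes it better on hazard. A7 has exactly the needed protection pattern (chain alcohol free, C3 alcohol silylated), so esterification with 20 and one desilylation would finish in 2 steps; this is clearly better than the 5 steps here.
- Against it here: loss of the C3 proton from A9 would give a stilbene and destroy the only stereocentre. The free chain alcohol can add to A9 intermolecularly. A8 itself requires an auxiliary-based construction of a 1,2-diarylpropane with four differentiated hydroxyls.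
- Structure: both plans form O1–C2; here it is formed before C2 is stereogenic, there as the last ring bond.
- Mechanism: trans control by thermodynamics is equal in both. Absolute control is by auxiliary there and by catalyst here, which is comparable in reliability, with the chosen plan better in atom economy.
- Step economy: better after the key step and about equal overall, because A8 would need roughly as many steps as 14.

Key step: step 12

Assumption: Rh2(S-PTTL)4 is taken to be the enantiomer that selects the benzylic hydrogen leading to 2R, by analogy with closely related 2-(4-oxygenated benzyloxy)aryl diazoacetates. If the sense proves opposite, Rh2(R-PTTL)4 is used and nothing else changes.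

Abbreviations: TBS = tert-butyldimethylsilyl, TIPS = triisopropylsilyl, TBDPS = tert-butyldiphenylsilyl.

**Step 1**
Reactants: 1 eugenol
Product: 3 dihydroconiferyl alcohol [4-(3-hydroxypropyl)-2-methoxyphenol], via bis(boryl) adduct 2 (not isolated)
Conditions: 9-BBN (2.3 equiv), THF, 0 °C → rt; then aq. NaOH, H2O2, 0 °C → rt
Reagents that add atoms: 9-borabicyclo[3.3.1]nonane, B1C2CCCC1CCC2 (boron held in 2 only); hydrogen peroxide, OO (the new oxygen of 3)
Why: Brown hydroboration–oxidation: the bulky dialkylborane puts boron on the terminal alkene carbon only, one equivalent is consumed by the phenol as a borinate that hydrolyses in the work-up, and alkaline peroxide replaces C–B by C–O; no stereocentre is formed.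

**Step 2**
Reactants: 3 dihydroconiferyl alcohol
Product: 4 3-[4-(allyloxy)-3-methoxyphenyl]propan-1-ol
Conditions: allyl bromide, K2CO3, acetone, reflux
Reagents that add atoms: allyl bromide, C=CCBr
Why: Williamson ether synthesis: K2CO3 ionises only the phenol, so the primary alcohol should not be allylated.

**Step 3**
Reactants: 4 3-[4-(allyloxy)-3-methoxyphenyl]propan-1-ol
Product: 5 {3-[4-(allyloxy)-3-methoxyphenyl]propoxy}(tert-butyl)dimethylsilane
Conditions: TBSCl, imidazole, CH2Cl2, rt
Reagents that add atoms: tert-butyldimethylsilyl chloride, CC(C)(C)[Si](C)(C)Cl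
Why: Imidazole-promoted silylation of the only remaining hydroxyl; placing it after step 2 removes any phenol-versus-alcohol selectivity question.

**Step 4**
Reactants: 5 {3-[4-(allyloxy)-3-methoxyphenyl]propoxy}(tert-butyl)dimethylsilane
Product: 6 2-allyl-6-methoxy-4-[3-(TBS-oxy)propyl]phenol
Conditions: N,N-diethylaniline, 190 °C
Reagents that add atoms: none
Why: Aromatic Claisen rearrangement: the [3,3] shift delivers the allyl group to the single ortho position that bears hydrogen and tautomerisation restores the arene; the para position is blocked, so one regioisomer is expected.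

**Step 5**
Reactants: 7 vanillin
Product: 8 3-methoxy-4-(TIPS-oxy)benzaldehyde
Conditions: TIPSCl, imidazole, DMF, rt
Reagents that add atoms: triisopropylsilyl chloride, CC(C)[Si](Cl)(C(C)C)C(C)C
Why: Silylation of a phenol; TIPS is chosen because it should resist the amine base and hydride steps ahead far better than TBS, keeps ring B electron-rich for the insertion and shields that ring from the carbene.

**Step 6**
Reactants: 8 3-methoxy-4-(TIPS-oxy)benzaldehyde
Product: 9 [3-methoxy-4-(TIPS-oxy)phenyl]methanol
Conditions: NaBH4, THF/MeOH (4:1), 0 °C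
Reagents that add atoms: none
Why: Borohydride reduction of an aryl aldehyde; it is fast at 0 °C, so the aryl silyl ether sees alkoxide only briefly.

**Step 7**
Reactants: 6 2-allyl-6-methoxy-4-[3-(TBS-oxy)propyl]phenol; 9 [3-methoxy-4-(TIPS-oxy)phenyl]methanol
Product: 10 tert-butyl[3-(3-allyl-5-methoxy-4-{[3-methoxy-4-(TIPS-oxy)phenyl]methoxy}phenyl)propoxy]dimethylsilane
Conditions: PPh3, DIAD, toluene, 0 °C → rt
Reagents that add atoms: none
Why: Mitsunobu etherification: phenol 6 protonates the PPh3–DIAD betaine and its phenoxide displaces the oxyphosphonium of the primary benzylic alcohol 9 by SN2; this makes the future O1–C2 bond under neutral conditions and avoids both a self-ionising para-silyloxybenzyl halide and carbonate in a dipolar solvent, which can strip aryl silyl ethers.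

**Step 8**
Reactants: 10 allyl arene from step 7
Product: 11 2-[3-methoxy-2-{[3-methoxy-4-(TIPS-oxy)phenyl]methoxy}-5-{3-(TBS-oxy)propyl}phenyl]acetaldehyde
Conditions: OsO4 (2 mol %), NaIO4 (4 equiv), 2,6-lutidine, dioxane/H2O (3:1), rt
Reagents that add atoms: osmium tetroxide OsO4, O=[Os](=O)(=O)=O (catalytic oxygen carrier); sodium periodate NaIO4, [Na+].[O-]I(=O)(=O)=O (terminal oxygen source)
Why: Lemieux–Johnson oxidative cleavage: OsO4 dihydroxylates the monosubstituted alkene much faster than it touches the alkoxyarenes and NaIO4 cleaves the diol and regenerates the catalyst; 2,6-lutidine keeps the medium neutral for the silyl ethers and limits over-oxidation.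

**Step 9**
Reactants: 11 arylacetaldehyde from step 8
Product: 12 2-[3-methoxy-2-{[3-methoxy-4-(TIPS-oxy)phenyl]methoxy}-5-{3-(TBS-oxy)propyl}phenyl]acetic acid
Conditions: NaClO2, NaH2PO4, 2-methyl-2-butene (excess), t-BuOH/H2O, 0 °C → rt
Reagents that add atoms: sodium chlorite NaClO2, [Na+].[O-]Cl=O
Why: Pinnick oxidation: chlorous acid converts the aldehyde into the acid without enolisation, and the excess alkene removes hypochlorous acid before it can chlorinate the electron-rich rings; crude 11 is used at once because arylacetaldehydes store poorly.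

**Step 10**
Reactants: 12 arylacetic acid from step 9
Product: 13 methyl 2-[3-methoxy-2-{[3-methoxy-4-(TIPS-oxy)phenyl]methoxy}-5-{3-(TBS-oxy)propyl}phenyl]acetate
Conditions: TMSCHN2, toluene/MeOH (4:1), 0 °C
Reagents that add atoms: trimethylsilyldiazomethane, C[Si](C)(C)C=[N+]=[N-] (supplies the ester CH3 carbon)
Why: Esterification by diazomethane generated in situ from TMSCHN2 and methanol (protonation by the acid, then O-methylation of the carboxylate); no base is present that could touch the aryl silyl ether.

**Step 11**
Reactants: 13 methyl arylacetate from step 10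
Product: 14 methyl 2-diazo-2-[3-methoxy-2-{[3-methoxy-4-(TIPS-oxy)phenyl]methoxy}-5-{3-(TBS-oxy)propyl}phenyl]acetate
Conditions: p-ABSA, DBU, MeCN, 0 °C → rt
Reagents that add atoms: 4-acetamidobenzenesulfonyl azide, CC(=O)Nc1ccc(cc1)S(=O)(=O)N=[N+]=[N-]
Why: Regitz diazo transfer: DBU forms the benzylic ester enolate, which attacks the terminal nitrogen of the sulfonyl azide, and collapse of the adduct gives the aryldiazoacetate and the sulfonamide.

**Step 12**
Reactants: 14 aryldiazoacetate from step 11
Product: 16 methyl (2R,3R)-trans-7-methoxy-2-[3-methoxy-4-(TIPS-oxy)phenyl]-5-[3-(TBS-oxy)propyl]-2,3-dihydrobenzofuran-3-carboxylate, via cis ester 15 (not isolated)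
Conditions: Rh2(S-PTTL)4 (1 mol %), toluene, −78 → −40 °C; then DBU (1 equiv), rt → 50 °C
Reagents that add atoms: none
Why: The dirhodium tetracarboxylate expels N2 from 14 to give a donor/acceptor rhodium carbene at the future C3, and this electrophilic carbon engages an O–CH2–ring B hydrogen five atoms away in a concerted but asynchronous, hydride-transfer-like three-centre transition state, so that C2–C3 forms as C–H breaks. The closest known reaction type is the enantioselective intramolecular 1,5 C–H insertion of methyl 2-(2-benzyloxyaryl)-2-diazoacetates under chiral dirhodium carboxylate catalysis, which gives cis-2-aryl-2,3-dihydrobenzofuran-3-carboxylates. The dihydrofuran ring is closed by this 1,5-insertion through the five-atom array C3–C3a–C7a–O1–C2, and no other ring size is available on this tether. C2 is set by the catalyst, whose phthalimido walls should let only one of the two enantiotopic benzylic hydrogens reach the carbene, with retention at that carbon. C3 is expected to form cis first (15) because ester and ring B stay on the same side in the compact transition state, and DBU then removes the acidic C3–H (benzylic and alpha to the ester) so that reprotonation gives the more stable trans ester 16 under substrate control. C2 is not at risk in that equilibration because opening of the C3 enolate to a phenoxide would be a retro-5-endo-trig process in which the C2–O1 bond is orthogonal to the enolate pi system. Site selectivity is needed against the methoxy C–H bonds, the chain OCH2 group and arene cyclopropanation (Büchner reaction), and it is secured by the tether length, by the double activation of C2–H through O1 and the para-silyloxyaryl group, and by the bulk of the TIPS group on ring B. Carbene dimerisation is suppressed by the low temperature and by the donor/acceptor character of the carbene.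

**Step 13**
Reactants: 16 trans ester from step 12
Product: 17 [(2R,3S)-7-methoxy-2-[3-methoxy-4-(TIPS-oxy)phenyl]-5-[3-(TBS-oxy)propyl]-2,3-dihydrobenzofuran-3-yl]methanol
Conditions: LiBH4, THF, MeOH (1 equiv), 0 °C → rt
Reagents that add atoms: none
Why: Borohydride reduction of the ester to the primary alcohol; silyl ethers and the benzylic ether are inert, and since C3 already has the more stable trans arrangement the basic medium cannot erode it (the descriptor changes to 3S by priority only).

**Step 14**
Reactants: 17 alcohol from step 13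
Product: 18 tert-butyl{[(2R,3S)-7-methoxy-2-[3-methoxy-4-(TIPS-oxy)phenyl]-5-[3-(TBS-oxy)propyl]-2,3-dihydrobenzofuran-3-yl]methoxy}diphenylsilane
Conditions: TBDPSCl, imidazole, DMAP (cat.), CH2Cl2, rt
Reagents that add atoms: tert-butyl(chloro)diphenylsilane, CC(C)(C)[Si](Cl)(c1ccccc1)c1ccccc1
Why: Silylation of the primary alcohol; TBDPS is chosen because it should survive the acid solvolysis of step 15 yet fall to fluoride in step 17 together with the aryl TIPS group.

**Step 15**
Reactants: 18 tris-silyl ether from step 14
Product: 19 3-[(2R,3S)-3-{[(TBDPS)oxy]methyl}-7-methoxy-2-[3-methoxy-4-(TIPS-oxy)phenyl]-2,3-dihydrobenzofuran-5-yl]propan-1-ol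
Conditions: PPTS (0.3 equiv), MeOH/CH2Cl2, rt
Reagents that add atoms: none
Why: Acid-catalysed methanolysis: a primary alkyl TBS ether is solvolysed far faster than a TBDPS ether or an aryl TIPS ether, and the mild pyridinium acid should not ionise the O1–C2 bond while ring B is still silylated.

**Step 16**
Reactants: 19 chain alcohol from step 15; 20 ferulic acid
Product: 21 3-[(2R,3S)-3-{[(TBDPS)oxy]methyl}-7-methoxy-2-[3-methoxy-4-(TIPS-oxy)phenyl]-2,3-dihydrobenzofuran-5-yl]propyl (E)-3-(4-hydroxy-3-methoxyphenyl)prop-2-enoate
Conditions: PPh3, DIAD, THF, 0 °C → rt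
Reagents that add atoms: none
Why: Mitsunobu esterification: the carboxylic acid is the only pronucleophile acidic enough to be carried through the betaine, so its carboxylate displaces the oxyphosphonium of the sole free alcohol and the phenol of 20 needs no protection; the (E)-alkene is untouched.

**Step 17**
Reactants: 21 silylated ester from step 16
Product: 22 3-[(2R,3S)-2-(4-hydroxy-3-methoxyphenyl)-3-(hydroxymethyl)-7-methoxy-2,3-dihydrobenzofuran-5-yl]propyl (E)-3-(4-hydroxy-3-methoxyphenyl)prop-2-enoate
Conditions: TBAF, AcOH (1:1), THF, 0 °C → rt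
Reagents that add atoms: none
Why: Fluoride cleavage of the aryl TIPS and primary TBDPS ethers; acetic acid buffers the phenoxide formed, which should protect the cinnamate ester and prevent opening of the O1–C2 bond through a para-quinone methide, so C2 and C3 are retained.

**Compound list**

1 | eugenol (4-allyl-2-methoxyphenol) | COc1cc(CC=C)ccc1O | starting material
2 | 9-[3-(4-{[9-borabicyclo[3.3.1]nonan-9-yl]oxy}-3-methoxyphenyl)propyl]-9-borabicyclo[3.3.1]nonane | COc1cc(CCCB2C3CCCC2CCC3)ccc1OB1C2CCCC1CCC2 | intermediate (not isolated)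
3 | 4-(3-hydroxypropyl)-2-methoxyphenol | COc1cc(CCCO)ccc1O | intermediate
4 | 3-[4-(allyloxy)-3-methoxyphenyl]propan-1-ol | C=CCOc1ccc(CCCO)cc1OC | intermediate
5 | {3-[4-(allyloxy)-3-methoxyphenyl]propoxy}(tert-butyl)dimethylsilane | C=CCOc1ccc(CCCO[Si](C)(C)C(C)(C)C)cc1OC | intermediate
6 | 2-allyl-4-{3-[(tert-butyldimethylsilyl)oxy]propyl}-6-methoxyphenol | C=CCc1cc(CCCO[Si](C)(C)C(C)(C)C)cc(OC)c1O | intermediate
7 | vanillin (4-hydroxy-3-methoxybenzaldehyde) | COc1cc(C=O)ccc1O | starting material
8 | 3-methoxy-4-[(triisopropylsilyl)oxy]benzaldehyde | COc1cc(C=O)ccc1O[Si](C(C)C)(C(C)C)C(C)C | intermediate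
9 | {3-methoxy-4-[(triisopropylsilyl)oxy]phenyl}methanol | COc1cc(CO)ccc1O[Si](C(C)C)(C(C)C)C(C)C | intermediate
10 | tert-butyl[3-(3-allyl-5-methoxy-4-{[3-methoxy-4-(triisopropylsilyloxy)phenyl]methoxy}phenyl)propoxy]dimethylsilane | C=CCc1cc(CCCO[Si](C)(C)C(C)(C)C)cc(OC)c1OCc1ccc(O[Si](C(C)C)(C(C)C)C(C)C)c(OC)c1 | intermediate
11 | 2-[5-{3-[(tert-butyldimethylsilyl)oxy]propyl}-3-methoxy-2-({3-methoxy-4-[(triisopropylsilyl)oxy]phenyl}methoxy)phenyl]acetaldehyde | O=CCc1cc(CCCO[Si](C)(C)C(C)(C)C)cc(OC)c1OCc1ccc(O[Si](C(C)C)(C(C)C)C(C)C)c(OC)c1 | intermediate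
12 | 2-[5-{3-[(tert-butyldimethylsilyl)oxy]propyl}-3-methoxy-2-({3-methoxy-4-[(triisopropylsilyl)oxy]phenyl}methoxy)phenyl]acetic acid | OC(=O)Cc1cc(CCCO[Si](C)(C)C(C)(C)C)cc(OC)c1OCc1ccc(O[Si](C(C)C)(C(C)C)C(C)C)c(OC)c1 | intermediate
13 | methyl 2-[5-{3-[(tert-butyldimethylsilyl)oxy]propyl}-3-methoxy-2-({3-methoxy-4-[(triisopropylsilyl)oxy]phenyl}methoxy)phenyl]acetate | COC(=O)Cc1cc(CCCO[Si](C)(C)C(C)(C)C)cc(OC)c1OCc1ccc(O[Si](C(C)C)(C(C)C)C(C)C)c(OC)c1 | intermediate
14 | methyl 2-diazo-2-[5-{3-[(tert-butyldimethylsilyl)oxy]propyl}-3-methoxy-2-({3-methoxy-4-[(triisopropylsilyl)oxy]phenyl}methoxy)phenyl]acetate | COC(=O)C(=[N+]=[N-])c1cc(CCCO[Si](C)(C)C(C)(C)C)cc(OC)c1OCc1ccc(O[Si](C(C)C)(C(C)C)C(C)C)c(OC)c1 | intermediate (precursor of the key step)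
15 | methyl (2R,3S)-cis-5-{3-[(tert-butyldimethylsilyl)oxy]propyl}-7-methoxy-2-{3-methoxy-4-[(triisopropylsilyl)oxy]phenyl}-2,3-dihydrobenzofuran-3-carboxylate | CC(C)(C)[Si](C)(C)OCCCc1cc(OC)c2c(c1)[C@H](C(=O)OC)[C@H](c3ccc(O[Si](C(C)C)(C(C)C)C(C)C)c(OC)c3)O2 | intermediate (not isolated)
16 | methyl (2R,3R)-trans-5-{3-[(tert-butyldimethylsilyl)oxy]propyl}-7-methoxy-2-{3-methoxy-4-[(triisopropylsilyl)oxy]phenyl}-2,3-dihydrobenzofuran-3-carboxylate | CC(C)(C)[Si](C)(C)OCCCc1cc(OC)c2c(c1)[C@@H](C(=O)OC)[C@H](c3ccc(O[Si](C(C)C)(C(C)C)C(C)C)c(OC)c3)O2 | intermediate (product of the key step)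
17 | [(2R,3S)-5-{3-[(tert-butyldimethylsilyl)oxy]propyl}-7-methoxy-2-{3-methoxy-4-[(triisopropylsilyl)oxy]phenyl}-2,3-dihydrobenzofuran-3-yl]methanol | CC(C)(C)[Si](C)(C)OCCCc1cc(OC)c2c(c1)[C@@H](CO)[C@H](c3ccc(O[Si](C(C)C)(C(C)C)C(C)C)c(OC)c3)O2 | intermediate
18 | tert-butyl{[(2R,3S)-5-{3-[(tert-butyldimethylsilyl)oxy]propyl}-7-methoxy-2-{3-methoxy-4-[(triisopropylsilyl)oxy]phenyl}-2,3-dihydrobenzofuran-3-yl]methoxy}diphenylsilane | CC(C)(C)[Si](C)(C)OCCCc1cc(OC)c2c(c1)[C@@H](CO[Si](c3ccccc3)(c3ccccc3)C(C)(C)C)[C@H](c3ccc(O[Si](C(C)C)(C(C)C)C(C)C)c(OC)c3)O2 | intermediate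
19 | 3-[(2R,3S)-3-{[(tert-butyldiphenylsilyl)oxy]methyl}-7-methoxy-2-{3-methoxy-4-[(triisopropylsilyl)oxy]phenyl}-2,3-dihydrobenzofuran-5-yl]propan-1-ol | OCCCc1cc(OC)c2c(c1)[C@@H](CO[Si](c3ccccc3)(c3ccccc3)C(C)(C)C)[C@H](c3ccc(O[Si](C(C)C)(C(C)C)C(C)C)c(OC)c3)O2 | intermediate
20 | ferulic acid [(E)-3-(4-hydroxy-3-methoxyphenyl)prop-2-enoic acid] | COc1cc(/C=C/C(=O)O)ccc1O | starting material
21 | 3-[(2R,3S)-3-{[(tert-butyldiphenylsilyl)oxy]methyl}-7-methoxy-2-{3-methoxy-4-[(triisopropylsilyl)oxy]phenyl}-2,3-dihydrobenzofuran-5-yl]propyl (E)-3-(4-hydroxy-3-methoxyphenyl)prop-2-enoate | COc1cc(/C=C/C(=O)OCCCc2cc(OC)c3c(c2)[C@@H](CO[Si](c4ccccc4)(c4ccccc4)C(C)(C)C)[C@H](c2ccc(O[Si](C(C)C)(C(C)C)C(C)C)c(OC)c2)O3)ccc1O | intermediate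
22 | 3-[(2R,3S)-2-(4-hydroxy-3-methoxyphenyl)-3-(hydroxymethyl)-7-methoxy-2,3-dihydrobenzofuran-5-yl]propyl (E)-3-(4-hydroxy-3-methoxyphenyl)prop-2-enoate | COc1cc(/C=C/C(=O)OCCCc2cc(OC)c3c(c2)[C@@H](CO)[C@H](c2ccc(O)c(OC)c2)O3)ccc1O | target

**Step count and risk**

Total: 17 steps. Longest linear sequence: 15 steps (steps 1–4, 7–15, 16 and 17, from 1 to 22); steps 5 and 6 form the ring B branch.

Step 12 (key step). The most likely failure is insufficient discrimination between the two enantiotopic benzylic hydrogens. The C7 methoxy group twists the benzyloxy arm, and the very electron-rich ring B makes the hydride-transfer component early. A second risk is slow base equilibration at C3.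
- Fallback (auxiliary control instead of catalyst control), setting out from 12 and returning at 17.
- Acid 12 is esterified (EDC·HCl, DMAP, CH2Cl2) with (R)-2-hydroxy-1-(pyrrolidin-1-yl)propan-1-one to give the lactamide ester (R)-1-oxo-1-(pyrrolidin-1-yl)propan-2-yl arylacetate F1.
- Diazo transfer (p-ABSA, DBU, MeCN) gives the corresponding diazo ester F2.
- Insertion with the matched enantiomer of Rh2(DOSP)4, dirhodium tetrakis[N-(4-dodecylbenzenesulfonyl)prolinate], in CH2Cl2 is expected to give the trans (2R,3R) auxiliary ester F3 as a separable diastereomer, since auxiliary and matched catalyst act together.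
- LiBH4 in THF then releases the auxiliary and gives 17.
- The R auxiliary is written on the assumption that, with whichever catalyst enantiomer matches it, it leads to 2R; otherwise the mirror-image auxiliary would be taken.

Step 7. The most likely failure is slow attack by the doubly ortho-substituted phenoxide, which would leave time for the activated benzylic oxyphosphonium ion to ionise and alkylate the hydrazide or an arene carbon.
- Fallback (preformed electrophile and SN2 alkylation), setting out from 9 and returning at 10.
- 9 is converted by an Appel reaction (CBr4, PPh3, CH2Cl2, 0 °C) into [4-(bromomethyl)-2-methoxyphenoxy]triisopropylsilane F4.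
- F4 is used at once to alkylate 6 (K2CO3, acetone, rt), giving 10.

Step 16. The most likely failure is competing O-alkylation of a phenol, or a slow reaction because of poor solubility of the free acid.
- Fallback (acyl activation of a protected acid), setting out from 20 and 19 and returning at 22.
- 20 is silylated on both oxygens (TIPSCl, imidazole, DMF) to give triisopropylsilyl (E)-3-[3-methoxy-4-(triisopropylsilyloxy)phenyl]prop-2-enoate F5.
- The silyl ester is hydrolysed (K2CO3, MeOH/THF/H2O, 0 °C) to give (E)-3-[3-methoxy-4-(triisopropylsilyloxy)phenyl]prop-2-enoic acid F6.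
- Steglich esterification of F6 with 19 (EDC·HCl, DMAP, CH2Cl2) gives the tris-silyl ester F7.
- TBAF/AcOH in THF converts F7 into 22.

Step 17. The most likely failure is fluoride basicity causing cleavage or transesterification of the phenolic cinnamate, or phenoxide-triggered opening of the O1–C2 bond with loss of configuration at C2.
- Fallback (final unmasking under mild acid instead of fluoride), setting out from 17 and returning at 22.
- 17 is converted (3,4-dihydro-2H-pyran, PPTS, CH2Cl2) into its tetrahydropyranyl ether F8.
- TBAF in THF (0 °C → rt) removes both the chain TBS and the aryl TIPS group before any cinnamate is present, giving the phenol–alcohol F9.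
- Mitsunobu esterification of F9 with 20 (PPh3, DIAD, THF) gives the tetrahydropyranyl-protected ester F10.
- PPTS in MeOH at rt converts F10 into 22.

**Further compounds**

F1 | step 12 | (R)-1-oxo-1-(pyrrolidin-1-yl)propan-2-yl 2-[5-{3-[(tert-butyldimethylsilyl)oxy]propyl}-3-methoxy-2-({3-methoxy-4-[(triisopropylsilyl)oxy]phenyl}methoxy)phenyl]acetate | CC(C)(C)[Si](C)(C)OCCCc1cc(OC)c(OCc2ccc(O[Si](C(C)C)(C(C)C)C(C)C)c(OC)c2)c(c1)CC(=O)O[C@H](C)C(=O)N1CCCC1
F2 | step 12 | (R)-1-oxo-1-(pyrrolidin-1-yl)propan-2-yl 2-diazo-2-[5-{3-[(tert-butyldimethylsilyl)oxy]propyl}-3-methoxy-2-({3-methoxy-4-[(triisopropylsilyl)oxy]phenyl}methoxy)phenyl]acetate | CC(C)(C)[Si](C)(C)OCCCc1cc(OC)c(OCc2ccc(O[Si](C(C)C)(C(C)C)C(C)C)c(OC)c2)c(c1)C(=[N+]=[N-])C(=O)O[C@H](C)C(=O)N1CCCC1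
F3 | step 12 | (R)-1-oxo-1-(pyrrolidin-1-yl)propan-2-yl (2R,3R)-trans-5-{3-[(tert-butyldimethylsilyl)oxy]propyl}-7-methoxy-2-{3-methoxy-4-[(triisopropylsilyl)oxy]phenyl}-2,3-dihydrobenzofuran-3-carboxylate | CC(C)(C)[Si](C)(C)OCCCc1cc(OC)c2c(c1)[C@@H](C(=O)O[C@H](C)C(=O)N1CCCC1)[C@H](c3ccc(O[Si](C(C)C)(C(C)C)C(C)C)c(OC)c3)O2
F4 | step 7 | [4-(bromomethyl)-2-methoxyphenoxy]triisopropylsilane | COc1cc(CBr)ccc1O[Si](C(C)C)(C(C)C)C(C)C
F5 | step 16 | triisopropylsilyl (E)-3-{3-methoxy-4-[(triisopropylsilyl)oxy]phenyl}prop-2-enoate | COc1cc(/C=C/C(=O)O[Si](C(C)C)(C(C)C)C(C)C)ccc1O[Si](C(C)C)(C(C)C)C(C)C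
F6 | step 16 | (E)-3-{3-methoxy-4-[(triisopropylsilyl)oxy]phenyl}prop-2-enoic acid | COc1cc(/C=C/C(=O)O)ccc1O[Si](C(C)C)(C(C)C)C(C)C
F7 | step 16 | 3-[(2R,3S)-3-{[(tert-butyldiphenylsilyl)oxy]methyl}-7-methoxy-2-{3-methoxy-4-[(triisopropylsilyl)oxy]phenyl}-2,3-dihydrobenzofuran-5-yl]propyl (E)-3-{3-methoxy-4-[(triisopropylsilyl)oxy]phenyl}prop-2-enoate | COc1cc(/C=C/C(=O)OCCCc2cc(OC)c3c(c2)[C@@H](CO[Si](c4ccccc4)(c4ccccc4)C(C)(C)C)[C@H](c2ccc(O[Si](C(C)C)(C(C)C)C(C)C)c(OC)c2)O3)ccc1O[Si](C(C)C)(C(C)C)C(C)C
F8 | step 17 | tert-butyl{3-[(2R,3S)-7-methoxy-2-{3-methoxy-4-[(triisopropylsilyl)oxy]phenyl}-3-{[(tetrahydro-2H-pyran-2-yl)oxy]methyl}-2,3-dihydrobenzofuran-5-yl]propoxy}dimethylsilane (both acetal epimers) | CC(C)(C)[Si](C)(C)OCCCc1cc(OC)c2c(c1)[C@@H](COC1CCCCO1)[C@H](c3ccc(O[Si](C(C)C)(C(C)C)C(C)C)c(OC)c3)O2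
F9 | step 17 | 4-[(2R,3S)-5-(3-hydroxypropyl)-7-methoxy-3-{[(tetrahydro-2H-pyran-2-yl)oxy]methyl}-2,3-dihydrobenzofuran-2-yl]-2-methoxyphenol (both acetal epimers) | OCCCc1cc(OC)c2c(c1)[C@@H](COC1CCCCO1)[C@H](c3ccc(O)c(OC)c3)O2
F10 | step 17 | 3-[(2R,3S)-2-(4-hydroxy-3-methoxyphenyl)-7-methoxy-3-{[(tetrahydro-2H-pyran-2-yl)oxy]methyl}-2,3-dihydrobenzofuran-5-yl]propyl (E)-3-(4-hydroxy-3-methoxyphenyl)prop-2-enoate (both acetal epimers) | COc1cc(/C=C/C(=O)OCCCc2cc(OC)c3c(c2)[C@@H](COC2CCCCO2)[C@H](c2ccc(O)c(OC)c2)O3)ccc1O
A1 | alternative 1 | (2R,3S)-trans-5-allyl-7-methoxy-2-{3-methoxy-4-[(triisopropylsilyl)oxy]phenyl}-3-{[(triisopropylsilyl)oxy]methyl}-2,3-dihydrobenzofuran | C=CCc1cc(OC)c2c(c1)[C@@H](CO[Si](C(C)C)(C(C)C)C(C)C)[C@H](c3ccc(O[Si](C(C)C)(C(C)C)C(C)C)c(OC)c3)O2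
A2 | alternative 1 | 4-allyl-2-methoxy-6-{1-[(4-methylphenyl)sulfonyl]-2-[(triisopropylsilyl)oxy]ethyl}phenol (racemic) | C=CCc1cc(OC)c(O)c(c1)C(CO[Si](C(C)C)(C(C)C)C(C)C)S(=O)(=O)c1ccc(C)cc1
A3 | alternative 1 | (2R,5R)-1-{3-methoxy-4-[(triisopropylsilyl)oxy]benzyl}-2,5-dimethylthiolan-1-ium trifluoromethanesulfonate | C[C@@H]1CC[C@@H](C)[S+]1Cc1ccc(O[Si](C(C)C)(C(C)C)C(C)C)c(OC)c1.[O-]S(=O)(=O)C(F)(F)F
A4 | alternative 1 | 4-allyl-2-methoxy-6-{2-[(triisopropylsilyl)oxy]ethylidene}cyclohexa-2,4-dien-1-one (ortho-quinone methide) | C=CCC1=CC(=CCO[Si](C(C)C)(C(C)C)C(C)C)C(=O)C(OC)=C1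
A5 | alternative 2 | (2R,3S)-trans-3-{[(tert-butyldiphenylsilyl)oxy]methyl}-5-{3-[(tert-butyldimethylsilyl)oxy]propyl}-2-{3-methoxy-4-[(triisopropylsilyl)oxy]phenyl}-2,3-dihydrobenzofuran-7-ol | CC(C)(C)[Si](C)(C)OCCCc1cc(O)c2c(c1)[C@@H](CO[Si](c3ccccc3)(c3ccccc3)C(C)(C)C)[C@H](c3ccc(O[Si](C(C)C)(C(C)C)C(C)C)c(OC)c3)O2
A6 | alternative 2 | (1R,2S)-1-(ethynyloxy)-1-{3-methoxy-4-[(triisopropylsilyl)oxy]phenyl}-2-(4-{3-[(tert-butyldimethylsilyl)oxy]propyl}furan-2-yl)-3-[(tert-butyldiphenylsilyl)oxy]propane | CC(C)(C)[Si](C)(C)OCCCc1coc(c1)[C@@H](CO[Si](c2ccccc2)(c2ccccc2)C(C)(C)C)[C@H](c2ccc(O[Si](C(C)C)(C(C)C)C(C)C)c(OC)c2)OC#C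
A7 | alternative 3 | 4-[(2R,3S)-trans-3-{[(tert-butyldiphenylsilyl)oxy]methyl}-5-(3-hydroxypropyl)-7-methoxy-2,3-dihydrobenzofuran-2-yl]-2-methoxyphenol | OCCCc1cc(OC)c2c(c1)[C@@H](CO[Si](c3ccccc3)(c3ccccc3)C(C)(C)C)[C@H](c3ccc(O)c(OC)c3)O2
A8 | alternative 3 | (2S)-3-[(tert-butyldiphenylsilyl)oxy]-2-[2-hydroxy-5-(3-hydroxypropyl)-3-methoxyphenyl]-1-(4-hydroxy-3-methoxyphenyl)propan-1-ol (either C1 epimer) | OCCCc1cc(OC)c(O)c(c1)[C@@H](CO[Si](c2ccccc2)(c2ccccc2)C(C)(C)C)C(O)c1ccc(O)c(OC)c1
A9 | alternative 3 | 4-{3-[(tert-butyldiphenylsilyl)oxy]-2-[2-hydroxy-5-(3-hydroxypropyl)-3-methoxyphenyl]propylidene}-2-methoxycyclohexa-2,5-dien-1-one (para-quinone methide, C3 configured as in A8) | OCCCc1cc(OC)c(O)c(c1)[C@@H](CO[Si](c2ccccc2)(c2ccccc2)C(C)(C)C)C=C1C=CC(=O)C(OC)=C1
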